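**Retrosynthetic overview**
1. Target 17 ⇒ anodic cross-coupling of the two acetic acids 15 and 16, which forms the central C12–C12′ bond last.
2. 15 and 16 ⇒ one keto acid 13 (C10 ketone: equatorial methyl addition plus acetylation, or methylenation).
3. 13 ⇒ oxepene 9: a singlet-oxygen ene reaction puts oxygen on C3, then hydrogenation and saponification.
4. 9 ⇒ tertiary silyl peroxide 8: oxygen is inserted into the C7–CMe2 bond and the C2–C3 bond is closed in one operation (oxepane ring).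
5. 8 ⇒ (+)-verbenone 1 by cuprate addition/alkylation and cyclobutane fragmentation. Ring order: cyclohexane (from 1) → oxepane → union of the two bicycles.

Assumption: (1R,5R)-(+)-verbenone (1) is bought as such; it is the only source of chirality.
Labels used for one half: O1, C2 (CMe2), C3 (CH–O), C4, C5, C6 (quaternary C–Me), C7 (CH–O1), C8, C9, C10, C11 (CH), C12 (CH2), C13 (carboxyl carbon, lost on coupling).

**Step 1**
Reactants: 1 (1R,5R)-(+)-verbenone; 2 trimethyl(prop-1-yn-1-yl)silane; 3 methyl bromoacetate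
Product: 5 methyl 2-[(1R,3S,4S,5S)-4,6,6-trimethyl-2-oxo-4-[3-(trimethylsilyl)prop-2-yn-1-yl]bicyclo[3.1.1]heptan-3-yl]acetate, via lithium enolate 4 (not isolated)
Conditions: 2, n-BuLi, TMEDA, THF, −20 °C; CuI, −40 °C; 1, −40→0 °C; then 3, HMPA, −40→20 °C; aq. NH4Cl
Reagents that add atoms: none
Why: Cuprate conjugate addition of the silyl-capped propargyl group to the β,β-disubstituted enone makes the C6 quaternary centre on the face anti to the gem-dimethyl bridge (chain trans to the future C7 substituent); only C3 of the bicycle can enolise (C1 is a bridgehead), so enolate 4 is alkylated regiospecifically (three-component enone coupling), and the new α-centre is corrected in step 2.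

**Step 2**
Reactants: 5 methyl 2-[(1R,3S,4S,5S)-4,6,6-trimethyl-2-oxo-4-[3-(trimethylsilyl)prop-2-yn-1-yl]bicyclo[3.1.1]heptan-3-yl]acetate
Product: 6 methyl 2-[(1R,2S,3S)-2-methyl-6-oxo-3-(prop-1-en-2-yl)-2-[3-(trimethylsilyl)prop-2-yn-1-yl]cyclohexyl]acetate
Conditions: p-TsOH·H2O (20 mol %), benzene, 80 °C
Reagents that add atoms: none
Why: Acid-promoted fragmentation of the cyclobutyl ketone: the ring bond between the carbonyl α-carbon and the CMe2 carbon ionises to enol plus tertiary cation, which loses a methyl proton (E1) to the isopropenyl group (the isopropylidene isomer suffers allylic strain against the quaternary neighbour); the alkynylsilane cannot capture the cation, C11 epimerises through the enol to the all-equatorial ketone, and C7 keeps the configuration bought with 1.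

**Step 3**
Reactants: 6 methyl 2-[(1R,2S,3S)-2-methyl-6-oxo-3-(prop-1-en-2-yl)-2-[3-(trimethylsilyl)prop-2-yn-1-yl]cyclohexyl]acetate
Product: 7 methyl 2-[(1R,2S,3S)-2-methyl-6-oxo-3-(prop-1-en-2-yl)-2-[(2Z)-3-(trimethylsilyl)prop-2-en-1-yl]cyclohexyl]acetate
Conditions: H2 (1 atm), Pd/CaCO3 poisoned by Pb(OAc)2, quinoline, hexane–EtOAc, 20 °C
Reagents that add atoms: hydrogen, [H][H]
Why: Lindlar cis-semihydrogenation of the silylalkyne gives the (Z)-vinylsilane; the 1,1-disubstituted alkene and the ketone are not reduced.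

**Step 4**
Reactants: 7 methyl 2-[(1R,2S,3S)-2-methyl-6-oxo-3-(prop-1-en-2-yl)-2-[(2Z)-3-(trimethylsilyl)prop-2-en-1-yl]cyclohexyl]acetate
Product: 8 methyl 2-[(1R,2S,3R)-2-methyl-6-oxo-3-[2-(triethylsilylperoxy)propan-2-yl]-2-[(2Z)-3-(trimethylsilyl)prop-2-en-1-yl]cyclohexyl]acetate
Conditions: Co(acac)2 (10 mol %), O2 (1 atm), Et3SiH, ClCH2CH2Cl, 20 °C
Reagents that add atoms: dioxygen, O=O; triethylsilane, CC[SiH](CC)CC
Why: Mukaiyama–Isayama silylperoxidation: cobalt-hydride hydrogen-atom transfer to the isopropenyl group gives the tertiary radical, which O2 traps (faster under 1 atm O2 than 5-exo cyclisation) before silyl transfer; the internal vinylsilane reacts far more slowly and no stereocentre is formed.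

**Step 5**
Reactants: 8 methyl 2-[(1R,2S,3R)-2-methyl-6-oxo-3-[2-(triethylsilylperoxy)propan-2-yl]-2-[(2Z)-3-(trimethylsilyl)prop-2-en-1-yl]cyclohexyl]acetate
Product: 9 methyl 2-[(5aR,6R,9aR)-2,2,5a-trimethyl-7-oxo-2,5,5a,6,7,8,9,9a-octahydro-1-benzoxepin-6-yl]acetate
Conditions: Me3SiOTf (20 mol %), 2,6-di-tert-butyl-4-methylpyridine, CH2Cl2, −78→−30 °C
Reagents that add atoms: none
Why: Proposed new method: interrupted Hock (Criegee-type) rearrangement ended by a vinylsilane. Me3SiOTf silylates the distal peroxide oxygen; the O–O bond heterolyses with 1,2-shift of the secondary ring carbon C7 (a better migrating group than methyl, with retention at C7) to the 2-alkoxyprop-2-yl cation; this is captured by 7-membered ipso attack of the (Z)-vinylsilane, and loss of Me3Si+ (which turns the catalyst over and ends as Et3SiOSiMe3) gives the cis ring alkene. The closest known reactions are the Hock/Criegee rearrangement of tertiary peroxides and the acetal-initiated vinylsilane (silyl-Prins) cyclisation to tetrahydrooxepines; new is their union on an aliphatic silyl peroxide, which inserts the ring oxygen and closes the trans-fused oxepane in one step.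

**Step 6**
Reactants: 9 methyl 2-[(5aR,6R,9aR)-2,2,5a-trimethyl-7-oxo-2,5,5a,6,7,8,9,9a-octahydro-1-benzoxepin-6-yl]acetate
Product: 10 methyl 2-[(3R,5aR,6R,9aR)-3-hydroperoxy-2,2,5a-trimethyl-7-oxo-2,3,5a,6,7,8,9,9a-octahydro-1-benzoxepin-6-yl]acetate
Conditions: O2, hν (visible light), tetraphenylporphyrin (1 mol %), CH2Cl2, −20 °C
Reagents that add atoms: dioxygen, O=O
Why: Schenck ene reaction of singlet oxygen: the only allylic hydrogens are on C5, and only the pseudo-axial one (anti to the axial C6 methyl, on the face of H7) is aligned with the π system, so oxygen is delivered suprafacially to C3 on that face (3R) while the double bond moves to C4=C5.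

**Step 7**
Reactants: 10 methyl 2-[(3R,5aR,6R,9aR)-3-hydroperoxy-2,2,5a-trimethyl-7-oxo-2,3,5a,6,7,8,9,9a-octahydro-1-benzoxepin-6-yl]acetate
Product: 12 methyl 2-[(3R,5aR,6R,9aR)-3-hydroxy-2,2,5a-trimethyl-7-oxodecahydro-1-benzoxepin-6-yl]acetate, via allylic alcohol 11 (not isolated)
Conditions: H2 (1 atm), Pd/C, EtOAc, 20 °C
Reagents that add atoms: hydrogen, [H][H]
Why: Hydrogenolysis of the O–O bond to 11 followed by catalytic hydrogenation of the disubstituted alkene; C3 is untouched and ketone and ester survive.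

**Step 8**
Reactants: 12 methyl 2-[(3R,5aR,6R,9aR)-3-hydroxy-2,2,5a-trimethyl-7-oxodecahydro-1-benzoxepin-6-yl]acetate
Product: 13 2-[(3R,5aR,6R,9aR)-3-hydroxy-2,2,5a-trimethyl-7-oxodecahydro-1-benzoxepin-6-yl]acetic acid
Conditions: LiOH, THF–H2O, 20 °C; then aq. HCl to pH 3
Reagents that add atoms: lithium hydroxide, [Li+].[OH-]
Why: Ester saponification; any C11 epimer carried this far equilibrates through the enolate to the equatorial arm.

**Step 9**
Reactants: 13 2-[(3R,5aR,6R,9aR)-3-hydroxy-2,2,5a-trimethyl-7-oxodecahydro-1-benzoxepin-6-yl]acetic acid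
Product: 15 2-[(3R,5aR,6R,7S,9aR)-3,7-diacetoxy-2,2,5a,7-tetramethyldecahydro-1-benzoxepin-6-yl]acetic acid, via bromomagnesium alkoxide 14 (not isolated)
Conditions: MeMgBr (5 equiv), CeCl3, THF, −78→0 °C; then isopropenyl acetate, 0→40 °C; aq. NaH2PO4
Reagents that add atoms: methylmagnesium bromide, C[Mg]Br; isopropenyl acetate, CC(=C)OC(C)=O
Why: Cerium-assisted Grignard addition attacks the C10 carbonyl equatorially because the axial path is blocked by the syn-axial C6 methyl (as with 3,3,5-trimethylcyclohexanone), giving the axial tertiary alkoxide (7S in the name, C10); transesterification of both alkoxides of 14 with the enol ester gives the two acetates without activating the carboxylate, so the γ-lactone cannot form.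

**Step 10**
Reactants: 13 2-[(3R,5aR,6R,9aR)-3-hydroxy-2,2,5a-trimethyl-7-oxodecahydro-1-benzoxepin-6-yl]acetic acid
Product: 16 2-[(3R,5aR,6S,9aR)-3-hydroxy-2,2,5a-trimethyl-7-methylidenedecahydro-1-benzoxepin-6-yl]acetic acid
Conditions: Ph3PCH3Br, KOtBu (excess), THF–toluene, 0→60 °C; aq. NaH2PO4
Reagents that add atoms: methyltriphenylphosphonium bromide, C[P+](c1ccccc1)(c1ccccc1)c1ccccc1.[Br-]
Why: Wittig methylenation of the 2-substituted cyclohexanone; the acid and the alcohol are carried as salts and C11 stays in the thermodynamic equatorial configuration.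

**Step 11**
Reactants: 15 2-[(3R,5aR,6R,7S,9aR)-3,7-diacetoxy-2,2,5a,7-tetramethyldecahydro-1-benzoxepin-6-yl]acetic acid; 16 2-[(3R,5aR,6S,9aR)-3-hydroxy-2,2,5a-trimethyl-7-methylidenedecahydro-1-benzoxepin-6-yl]acetic acid (2 equiv)
Product: 17 (3R,5aR,6R,7S,9aR)-6-{2-[(3R,5aR,6S,9aR)-3-hydroxy-2,2,5a-trimethyl-7-methylidenedecahydro-1-benzoxepin-6-yl]ethyl}-2,2,5a,7-tetramethyldecahydro-1-benzoxepine-3,7-diyl diacetate
Conditions: MeOH, KOH (0.1 equiv), Pt anode and Pt cathode, undivided cell, constant current 0.25 A cm−2, 15 °C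
Reagents that add atoms: none
Why: Mixed Kolbe electrolysis: anodic decarboxylation of both carboxylates gives the two primary C12 radicals, which combine at the Pt surface faster than they are oxidised further or rearrange; the cross product (statistical, favoured by the excess of 16) differs strongly in polarity from both homodimers, and no stereocentre is touched.

**Compound list**
1 | (1R,5R)-(+)-verbenone, (1R,5R)-4,6,6-trimethylbicyclo[3.1.1]hept-3-en-2-one | CC1=CC(=O)[C@@H]2C[C@H]1C2(C)C | starting material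
2 | trimethyl(prop-1-yn-1-yl)silane | CC#C[Si](C)(C)C | starting material
3 | methyl bromoacetate | COC(=O)CBr | starting material
4 | lithium (1R,4S,5S)-4,6,6-trimethyl-4-[3-(trimethylsilyl)prop-2-yn-1-yl]bicyclo[3.1.1]hept-2-en-2-olate | [Li]OC1=C[C@@](C)(CC#C[Si](C)(C)C)[C@H]2C[C@@H]1C2(C)C | intermediate
5 | methyl 2-[(1R,3S,4S,5S)-4,6,6-trimethyl-2-oxo-4-[3-(trimethylsilyl)prop-2-yn-1-yl]bicyclo[3.1.1]heptan-3-yl]acetate | O=C1[C@@H]2C[C@@H](C2(C)C)[C@](C)(CC#C[Si](C)(C)C)[C@@H]1CC(=O)OC | intermediate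
6 | methyl 2-[(1R,2S,3S)-2-methyl-6-oxo-3-(prop-1-en-2-yl)-2-[3-(trimethylsilyl)prop-2-yn-1-yl]cyclohexyl]acetate | O=C1CC[C@@H](C(C)=C)[C@](C)(CC#C[Si](C)(C)C)[C@H]1CC(=O)OC | intermediate
7 | methyl 2-[(1R,2S,3S)-2-methyl-6-oxo-3-(prop-1-en-2-yl)-2-[(2Z)-3-(trimethylsilyl)prop-2-en-1-yl]cyclohexyl]acetate | O=C1CC[C@@H](C(C)=C)[C@](C)(C/C=C\[Si](C)(C)C)[C@H]1CC(=O)OC | intermediate
8 | methyl 2-[(1R,2S,3R)-2-methyl-6-oxo-3-[2-(triethylsilylperoxy)propan-2-yl]-2-[(2Z)-3-(trimethylsilyl)prop-2-en-1-yl]cyclohexyl]acetate | O=C1CC[C@@H](C(C)(C)OO[Si](CC)(CC)CC)[C@](C)(C/C=C\[Si](C)(C)C)[C@H]1CC(=O)OC | intermediate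
9 | methyl 2-[(5aR,6R,9aR)-2,2,5a-trimethyl-7-oxo-2,5,5a,6,7,8,9,9a-octahydro-1-benzoxepin-6-yl]acetate | O=C1CC[C@H]2OC(C)(C)/C=C\C[C@]2(C)[C@H]1CC(=O)OC | intermediate
10 | methyl 2-[(3R,5aR,6R,9aR)-3-hydroperoxy-2,2,5a-trimethyl-7-oxo-2,3,5a,6,7,8,9,9a-octahydro-1-benzoxepin-6-yl]acetate | O=C1CC[C@H]2OC(C)(C)[C@H](OO)/C=C\[C@]2(C)[C@H]1CC(=O)OC | intermediate
11 | methyl 2-[(3R,5aR,6R,9aR)-3-hydroxy-2,2,5a-trimethyl-7-oxo-2,3,5a,6,7,8,9,9a-octahydro-1-benzoxepin-6-yl]acetate | O=C1CC[C@H]2OC(C)(C)[C@H](O)/C=C\[C@]2(C)[C@H]1CC(=O)OC | intermediate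
12 | methyl 2-[(3R,5aR,6R,9aR)-3-hydroxy-2,2,5a-trimethyl-7-oxodecahydro-1-benzoxepin-6-yl]acetate | O=C1CC[C@H]2OC(C)(C)[C@H](O)CC[C@]2(C)[C@H]1CC(=O)OC | intermediate
13 | 2-[(3R,5aR,6R,9aR)-3-hydroxy-2,2,5a-trimethyl-7-oxodecahydro-1-benzoxepin-6-yl]acetic acid | O=C1CC[C@H]2OC(C)(C)[C@H](O)CC[C@]2(C)[C@H]1CC(=O)O | intermediate
14 | tris(bromomagnesium) salt of 2-[(3R,5aR,6R,7S,9aR)-3,7-dihydroxy-2,2,5a,7-tetramethyldecahydro-1-benzoxepin-6-yl]acetic acid | Br[Mg]OC(=O)C[C@@H]1[C@@]2(C)CC[C@@H](O[Mg]Br)C(C)(C)O[C@@H]2CC[C@]1(C)O[Mg]Br | intermediate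
15 | 2-[(3R,5aR,6R,7S,9aR)-3,7-diacetoxy-2,2,5a,7-tetramethyldecahydro-1-benzoxepin-6-yl]acetic acid | OC(=O)C[C@@H]1[C@@]2(C)CC[C@@H](OC(C)=O)C(C)(C)O[C@@H]2CC[C@]1(C)OC(C)=O | intermediate
16 | 2-[(3R,5aR,6S,9aR)-3-hydroxy-2,2,5a-trimethyl-7-methylidenedecahydro-1-benzoxepin-6-yl]acetic acid | C=C1CC[C@H]2OC(C)(C)[C@H](O)CC[C@]2(C)[C@H]1CC(=O)O | intermediate
17 | (3R,5aR,6R,7S,9aR)-6-{2-[(3R,5aR,6S,9aR)-3-hydroxy-2,2,5a-trimethyl-7-methylidenedecahydro-1-benzoxepin-6-yl]ethyl}-2,2,5a,7-tetramethyldecahydro-1-benzoxepine-3,7-diyl diacetate (CNP0412606.2) | C=C1CC[C@H]2OC(C)(C)[C@H](O)CC[C@]2(C)[C@H]1CC[C@@H]1[C@@]2(C)CC[C@@H](OC(C)=O)C(C)(C)O[C@@H]2CC[C@]1(C)OC(C)=O | target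

**Step count and risks**
Total step count: 11. Longest linear sequence: 10 (steps 1–9 and 11).

Step 5 (the new oxygen-insertion/ring closure). Fallback with known chemistry, setting out from 8 and returning at 9: Bu4NF/AcOH (THF, 0 °C) frees the tertiary hydroperoxide F1. (CF3CO)2O/pyridine (CH2Cl2, 0 °C) followed by aqueous NaHCO3 runs the classical Criegee rearrangement and hydrolyses the ketal ester, giving the secondary alcohol F2 (retention at C7) and acetone. 2-Methoxypropene with pyridinium p-toluenesulfonate converts F2 into the mixed ketal F3. Me3SiOTf (CH2Cl2, −78 °C) then ionises F3, and the known acetal–vinylsilane cyclisation closes the oxepene 9.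

Step 9 (the hindered tertiary alkoxide may not acetylate, and any activation of the carboxyl group would give the cis γ-lactone). Fallback that couples first and methylates afterwards, setting out from 13 and 16 and returning at 17: 13 is acetylated (Ac2O, pyridine, aqueous work-up) to the acetoxy keto acid F4, and 16 is silylated (tBuMe2SiOTf, 2,6-lutidine; K2CO3/MeOH work-up) to the silyl ether acid F5. Cross-Kolbe electrolysis of F4 with F5 under the conditions of step 11 gives the keto heterodimer F6, which has no carboxyl group left to lactonise. MeTi(OiPr)3 (ketone-selective, equatorial delivery) followed by Ac2O/DMAP gives the silyl-protected diacetate F7, and HF·pyridine removes the silyl ether to give 17.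

Step 11 (statistical cross-selectivity, over-oxidation at the anode). Fallback setting out from 15 and 16 and returning at 17: N-hydroxyphthalimide and N,N′-diisopropylcarbodiimide convert 15 into the redox-active ester F8 and 16 into the redox-active ester F9. Nickel-electrocatalytic doubly decarboxylative C(sp3)–C(sp3) cross-coupling (NiCl2·6H2O, 2,2′:6′,2″-terpyridine, AgNO3, DMF, Mg anode and reticulated vitreous carbon cathode, F9 in three-fold excess) then joins the two halves reductively to give 17.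

**Further compounds**
F1 | step 5 | methyl 2-[(1R,2S,3R)-3-(2-hydroperoxypropan-2-yl)-2-methyl-6-oxo-2-[(2Z)-3-(trimethylsilyl)prop-2-en-1-yl]cyclohexyl]acetate | O=C1CC[C@@H](C(C)(C)OO)[C@](C)(C/C=C\[Si](C)(C)C)[C@H]1CC(=O)OC
F2 | step 5 | methyl 2-[(1R,2R,3R)-3-hydroxy-2-methyl-6-oxo-2-[(2Z)-3-(trimethylsilyl)prop-2-en-1-yl]cyclohexyl]acetate | O=C1CC[C@@H](O)[C@](C)(C/C=C\[Si](C)(C)C)[C@H]1CC(=O)OC
F3 | step 5 | methyl 2-[(1R,2R,3R)-3-[(2-methoxypropan-2-yl)oxy]-2-methyl-6-oxo-2-[(2Z)-3-(trimethylsilyl)prop-2-en-1-yl]cyclohexyl]acetate | O=C1CC[C@@H](OC(C)(C)OC)[C@](C)(C/C=C\[Si](C)(C)C)[C@H]1CC(=O)OC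
F4 | step 9 | 2-[(3R,5aR,6R,9aR)-3-acetoxy-2,2,5a-trimethyl-7-oxodecahydro-1-benzoxepin-6-yl]acetic acid | O=C1CC[C@H]2OC(C)(C)[C@H](OC(C)=O)CC[C@]2(C)[C@H]1CC(=O)O
F5 | step 9 | 2-[(3R,5aR,6S,9aR)-3-(tert-butyldimethylsilyloxy)-2,2,5a-trimethyl-7-methylidenedecahydro-1-benzoxepin-6-yl]acetic acid | C=C1CC[C@H]2OC(C)(C)[C@H](O[Si](C)(C)C(C)(C)C)CC[C@]2(C)[C@H]1CC(=O)O
F6 | step 9 | (3R,5aR,6R,9aR)-6-{2-[(3R,5aR,6S,9aR)-3-(tert-butyldimethylsilyloxy)-2,2,5a-trimethyl-7-methylidenedecahydro-1-benzoxepin-6-yl]ethyl}-2,2,5a-trimethyl-7-oxodecahydro-1-benzoxepin-3-yl acetate | C=C1CC[C@H]2OC(C)(C)[C@H](O[Si](C)(C)C(C)(C)C)CC[C@]2(C)[C@H]1CC[C@@H]1[C@@]2(C)CC[C@@H](OC(C)=O)C(C)(C)O[C@@H]2CCC1=O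
F7 | step 9 | tert-butyldimethylsilyl ether of 17 at the left-half C3 hydroxyl | C=C1CC[C@H]2OC(C)(C)[C@H](O[Si](C)(C)C(C)(C)C)CC[C@]2(C)[C@H]1CC[C@@H]1[C@@]2(C)CC[C@@H](OC(C)=O)C(C)(C)O[C@@H]2CC[C@]1(C)OC(C)=O
F8 | step 11 | 1,3-dioxoisoindolin-2-yl ester of 15 | O=C(C[C@@H]1[C@@]2(C)CC[C@@H](OC(C)=O)C(C)(C)O[C@@H]2CC[C@]1(C)OC(C)=O)ON1C(=O)c2ccccc2C1=O
F9 | step 11 | 1,3-dioxoisoindolin-2-yl ester of 16 | C=C1CC[C@H]2OC(C)(C)[C@H](O)CC[C@]2(C)[C@H]1CC(=O)ON1C(=O)c2ccccc2C1=O
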